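## Structural features

The target is a flavone: ring A (the benzo ring, C4a to C8a) is fused to the 4-pyranone ring C, phenyl ring B sits on C2, C5 carries a methoxy group, C7 a free hydroxyl, and C8 an N-methylpiperidine joined through its C2'. C2' is the only stereocentre; it is R (N1' > C8 > C3' > H) and has no neighbouring centre that could relay its configuration, so it has to be set absolutely. C2' is benzylic, bears N1' and lies between the C7 hydroxyl and O1 on C8a. The compound is therefore a phenolic Mannich base, and heterolysis of C2'-N1' pushed by an ortho oxygen gives an ortho-quinone methide whose reclosure scrambles C2'. This pathway is fastest for the zwitterion (phenoxide plus ammonium) on heating in protic media, and is slowed when the phenols are protonated, complexed or acylated and when ring A already carries the C4 acyl group. Other fragile points are the pyranone (hydride, hydroxide), the C5 methoxy group peri to C4=O (strong Lewis acids) and the basic tertiary amine (binds Lewis acids and metals, is quaternised by alkylating agents). The real difficulty is to create C2' in one configuration at a fully substituted position of a very electron-rich ring and to carry it through the construction of ring C; placing the piperidine at C8 and not at C6 is the second problem. The key step turns the lability into the bond-forming event: before ring C exists, the future C8 is flanked by two equivalent phenolic oxygens (the later C7-OH and O1), so C2' can be flattened on purpose into a methide and reclosed by nitrogen under a chiral acid. The same local symmetry settles C8 against C6.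

## Logic of the disconnections

**17 to 16.** The O1-C2 bond of ring C is cut and the C2=C3 unsaturation is returned to a carbonyl. Hemiketal formation from an ortho-hydroxyaryl 1,3-diketone and loss of water is the gentlest entry to a 4-pyranone. The gain is an open-chain diketone on a finished ring A. The forward step must use acid mild enough to leave C2'-N1' closed; the protonated amine and the acyl group on ring A work in its favour.

**16 to 14 and 15.** The C2-C3 bond is cut as a Claisen-type acylation of a methyl ketone enolate. Ring B and C2 arrive in one piece, and no phenol protection is spent if the enolate is formed inside a polyanion. The demand is that C-acylation outruns O-acylation.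

**14 to 12 and 13.** The C4-C4a bond is cut as an electrophilic acetylation. In 12 the two free ring positions are equivalent, each lies between a hydroxyl and the methoxy group, and whichever reacts, the neighbouring hydroxyl becomes O1 and the piperidine ends at C8. The demand is that the Lewis acid does not ionise C2'-N1' in what is the most electron-rich amine of the route.

**12 to 11.** N-CH3 is traced back to N-CO2CH3. The carbamate is what the preceding step needs (a non-basic nitrogen with one N-H), and its carbonyl carbon becomes the N-methyl carbon, so no deprotection and alkylation pair is required. The demand is that hydride is used before any ketone exists, which fixes the order of the endgame.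

**11 to 9, through 10.** The N1'-C2' bond is cut. This removes the ring and the stereocentre at once and leads to an acyclic, racemic carbinol whose two enantiomers converge on the planar 10. The demands are facial control on 10 and that 9 never meets an achiral acid. 9 is kept as the free, symmetric diol: masking one hydroxyl would fix the methide geometry but would make the two ring positions of 12 unequal and add steps.

**9 to 8 to 7.** The phenols are masked as fluoride-labile acetal ethers and the carbinol is traced to a ketone. 9 cannot survive acid, so the unmasking has to be done with fluoride. The ketone is a stable, storable intermediate and, with the phenols masked, is reduced without methide-mediated loss of oxygen. Racemic 8 is sufficient. The demand is a cool, non-acidic unmasking in which the released formaldehyde is trapped.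

**7 to 5 (metalated as 6) and 3.** The bond between the future C8 and C2' is cut. 6 is reached by directed metalation between the two acetal ethers. 3 delivers the five carbons and the nitrogen with the carbamate in place and, unlike an open-chain N-H carbamate aldehyde (kept as F8 in a fallback), offers neither an acidic N-H nor an enolisable aldehyde to the basic, hindered 6. The demand is attack at the ring carbonyl of 3 and not at its carbamate carbonyl.

**5 to 4; 3 to 1 and 2.** O-alkylation and N-acylation of commercial materials; no selectivity problem arises because 4 is symmetric and 1 has one N-H.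

## Other disconnections considered

**Alternative 1:** The cut is the C2=C3 double bond of ring C, with O1-C2 already present as the ester linkage of a C8a benzoate.
- Forward step: the acyl phosphorane A2 (the dibenzoate of 14 carrying CH=PPh3 on the acetyl carbon) would be heated in toluene. The ylide carbon adds to the carbonyl of the neighbouring C8a benzoate, the oxaphosphetane collapses with loss of triphenylphosphine oxide, and the 7-benzoate A1 of the target results. The C7 benzoate is out of reach and is removed afterwards.
- In favour: the closure is neutral, both phenols are acylated at that moment so the zwitterion pathway at C2' is shut, and the regiochemistry is fixed by proximity. On mildness of the ring C closure this is the better plan; in mechanistic reliability the two are equal, since both closures are established reaction types.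
- Against: it is an endgame only. It does not create C2' and would still need 12 and 14 from the chosen key step or an equivalent. A2 requires halogenation of the acetyl group and a phosphonium salt in a molecule that holds a nucleophilic tertiary amine and a ring A that halogenates readily. One equivalent of phosphine oxide and a final debenzoylation are added.
- Comparison: about five operations from 14 against one in the chosen plan, which is the better on step economy; on structure both use the C8a oxygen as the ring oxygen.

**Alternative 2:** The cut is C4'-C5' of the piperidine, made as an alkene on the finished flavone.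
- Forward step: the diene A4 would come from a Petasis borono-Mannich reaction of the C8 aldehyde A5 with N-methylallylamine and an allylboronate, then acetylation of the C7 hydroxyl. As its ammonium salt (to keep nitrogen off ruthenium) A4 would be closed with second-generation Grubbs catalyst to the tetrahydropyridine A3 with loss of ethene; hydrogenation and deacetylation would finish.
- In favour: the piperidine is built last on a flavone core that is easily available, three components are joined in one step, and the metathesis is among the most dependable ring closures. As a bond-forming event it is better precedented than the chosen key step, and the step count (about seven) is equal or slightly lower. It is also the more convergent plan.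
- Against: C2' is created in the Petasis step, where a secondary allylic amine and an allylboron reagent leave the asymmetric induction to a chiral diol catalyst on little ground. The free C7 hydroxyl that this reaction needs makes its product exactly the zwitterion-prone Mannich base. Formylation has to distinguish C8 from C6. A3 is both an allylic and a benzylic amine, so the hydrogenation has to spare C2'-N1' and the C2=C3 bond of ring C, and ruthenium hydrides can move the double bond into an enamine.
- Comparison: the chosen plan sets C2' before the acidic C7 hydroxyl and the ring ketone coexist and settles C8 against C6 by symmetry. Alternative 2 is weaker in stereocontrol and in late chemoselectivity.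

**Alternative 3:** The cut is the C8-C2' bond between ring A and an intact piperidine.
- Forward step: the bromide A7, with both phenols as piperidine-1-carboxylates, would add oxidatively to zerovalent palladium bearing a chiral ligand. Carboxylate-assisted metalation of an alpha-methylene C-H of one carbamate piperidine and reductive elimination would give the benzoxazinone A6. LiAlH4 would then turn the ring carbamate carbonyl into the N-methyl group and cleave the spectator carbamate, arriving at 12.
- In favour: it is the shortest line to 12 (about four steps against seven) and is the better plan on step economy. It needs no protecting groups and no fragile benzylic alcohol. In its use of the symmetric ring and of a carbamate carbon as the future N-methyl it is the equal of the chosen plan.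
- Against: enantioselective C-H arylations of this kind close five-membered rings through six-membered palladacycles, mostly at methyl or cyclopropyl C-H. Here a seven-membered palladacycle and a choice between enantiotopic hydrogens on an unactivated methylene are required, on a di-ortho-substituted bromide that is prone to protodebromination. Bromination of 5-methoxyresorcinol between the hydroxyls is not trivial either.
- Comparison: the chosen plan asks the substrate to ionise where its structure predisposes it to, while alternative 3 forces a bond for which the substrate has no bias. It is weaker in mechanistic security.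

Key step: step 6

Remark on the chemistry: which antipode of the chiral phosphoric acid delivers the R series cannot be derived reliably for this substrate; it is assigned from the sense that the first run shows. SEM = 2-(trimethylsilyl)ethoxymethyl. The configuration stays R from 11 to 17 because no CIP priority at C2' changes.

## Route

**Step 1**
Reactants: 1 piperidin-2-one; 2 methyl chloroformate
Product: 3 methyl 2-oxopiperidine-1-carboxylate
Conditions: n-BuLi, THF, −78 °C; then 2, −78 → 0 °C
Reagents that add atoms: none
Why: N-acylation of the lactam anion by addition–elimination at the chloroformate; the imide-type product has an activated ring carbonyl and no N-H, which is what step 3 needs.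

**Step 2**
Reactants: 4 5-methoxyresorcinol (5-methoxybenzene-1,3-diol)
Product: 5 1-methoxy-3,5-bis{[2-(trimethylsilyl)ethoxy]methoxy}benzene
Conditions: SEMCl (2.4 equiv), i-Pr2NEt, CH2Cl2, 0 °C → rt
Reagents that add atoms: 2-(trimethylsilyl)ethoxymethyl chloride (SEMCl), C[Si](C)(C)CCOCCl
Why: Williamson-type O-alkylation of both phenols; the O-CH2-O unit is a strong director for ortho-lithiation and can later be removed by fluoride without acid.

**Step 3**
Reactants: 5 1-methoxy-3,5-bis{[2-(trimethylsilyl)ethoxy]methoxy}benzene; 3 methyl 2-oxopiperidine-1-carboxylate
Product: 7 methyl N-[5-(4-methoxy-2,6-bis{[2-(trimethylsilyl)ethoxy]methoxy}phenyl)-5-oxopentyl]carbamate, via aryllithium 6 (not isolated)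
Conditions: n-BuLi (1.1 equiv), THF, 0 °C; then 3, −78 → −40 °C; aq. NH4Cl
Reagents that add atoms: none
Why: Directed ortho-metalation at the position between the two acetal ethers (cooperative direction), then ring-opening acyl substitution at the endocyclic carbonyl of the N-alkoxycarbonyl lactam; the tetrahedral adduct persists in the cold, so the hindered ketone is released only on quench and is not attacked twice.

**Step 4**
Reactants: 7 methyl N-[5-(4-methoxy-2,6-bis{[2-(trimethylsilyl)ethoxy]methoxy}phenyl)-5-oxopentyl]carbamate
Product: 8 racemic methyl N-[5-hydroxy-5-(4-methoxy-2,6-bis{[2-(trimethylsilyl)ethoxy]methoxy}phenyl)pentyl]carbamate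
Conditions: NaBH4, MeOH–THF, 0 °C → rt
Reagents that add atoms: none
Why: Borohydride reduction of the ketone leaves the carbamate untouched; with both phenols masked no methide can form, so the carbinol is not reduced further, and the racemate is sufficient because step 6 is enantioconvergent.

**Step 5**
Reactants: 8 racemic methyl N-[5-hydroxy-5-(4-methoxy-2,6-bis{[2-(trimethylsilyl)ethoxy]methoxy}phenyl)pentyl]carbamate
Product: 9 racemic methyl N-[5-(2,6-dihydroxy-4-methoxyphenyl)-5-hydroxypentyl]carbamate
Conditions: TBAF, ethylenediamine, THF–DMPU, 45 °C; cold aq. NH4Cl
Reagents that add atoms: none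
Why: Fluoride-induced fragmentation of the silylethyl acetal (attack at silicon, loss of ethene, collapse of the hemiacetal) frees both phenols in a basic medium in which hydroxide is too poor a leaving group for the benzylic carbinol to ionise; ethylenediamine traps the formaldehyde so that it cannot hydroxymethylate the ring.

**Step 6**
Reactants: 9 racemic methyl N-[5-(2,6-dihydroxy-4-methoxyphenyl)-5-hydroxypentyl]carbamate
Product: 11 methyl (2R)-2-(2,6-dihydroxy-4-methoxyphenyl)piperidine-1-carboxylate, via ortho-quinone methide 10 (not isolated)
Conditions: 3,3'-bis(2,4,6-triisopropylphenyl)-1,1'-binaphthyl-2,2'-diyl hydrogen phosphate (10 mol %; enantiomer chosen for the 2R configuration of 11), 3 Å MS, CH2Cl2 (0.02 M), −40 °C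
Reagents that add atoms: none
Why: Proposed new method: the chiral acid protonates the benzylic hydroxyl of 9 and the trioxygenated ring expels water, so both enantiomers of 9 converge on the planar methide 10 (equivalently its O-protonated benzylic cation paired with the chiral phosphate); the closest known reaction type is the chiral phosphoric acid catalysed conjugate addition of carbon, oxygen, sulfur and azole nitrogen nucleophiles to ortho-quinone methides generated from ortho-hydroxybenzyl alcohols, together with acid-catalysed intramolecular aza-Michael additions of carbamates, and what is new is a tethered carbamate on an alkyl-substituted methide. The carbamate nitrogen adds to the exocyclic methide carbon in a 6-exo-trig closure that forms N1'-C2', closes the piperidine and restores the aromatic ring. C2' is set by the catalyst alone: the phosphate bridges the methide oxygen and the carbamate N-H by hydrogen bonds, so nitrogen is delivered to one face inside the pocket of the 3,3'-aryl groups. The step needs facial selectivity on a planar carbon and nitrogen attack in preference to attack by a ring carbon of a second molecule. The substrate secures this through the four-carbon tether (six-membered transition state, high effective molarity in dilute solution), through the single N-H that serves as the hydrogen-bond handle, and through the two equivalent ortho hydroxyls, which make the methides formed through either oxygen and both side-chain geometries interconvertible by proton transfer, so that only one ion pair has to be differentiated. The carbamate is non-basic, so it does not neutralise the catalyst, and it is a poor leaving group in the cold, so the new centre should not reopen. Elimination to the ortho-hydroxystyrene is a possible side channel but should be reversible under the same acid.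

**Step 7**
Reactants: 11 methyl (2R)-2-(2,6-dihydroxy-4-methoxyphenyl)piperidine-1-carboxylate
Product: 12 5-methoxy-2-[(2R)-1-methylpiperidin-2-yl]benzene-1,3-diol
Conditions: LiAlH4 (6 equiv), THF, 0 °C → reflux; aq. Rochelle salt
Reagents that add atoms: none
Why: Hydride reduction of the carbamate through the formamide and iminium stages turns its carbonyl carbon into the N-methyl group; the phenols are present as aluminium phenoxides, no bond at C2' is involved, and the step is placed before any ketone exists.

**Step 8**
Reactants: 12 5-methoxy-2-[(2R)-1-methylpiperidin-2-yl]benzene-1,3-diol; 13 acetic anhydride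
Product: 14 1-{2,4-dihydroxy-6-methoxy-3-[(2R)-1-methylpiperidin-2-yl]phenyl}ethan-1-one
Conditions: 13 (1.2 equiv), BF3·OEt2 (6 equiv), CH2Cl2, 0 °C → rt; aq. NaOAc, then NaHCO3
Reagents that add atoms: none
Why: Friedel–Crafts C-acetylation at the only free ring positions, which are equivalent by rotation about the aryl–C2' bond; nitrogen is tied up as its BF3 adduct and the phenol oxygens are bound to boron, which should suppress methide formation at C2', and the product is held as a difluoroboron chelate through the hydroxyl, so the methoxy group is not cleaved.

**Step 9**
Reactants: 14 1-{2,4-dihydroxy-6-methoxy-3-[(2R)-1-methylpiperidin-2-yl]phenyl}ethan-1-one; 15 benzoyl chloride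
Product: 17 7-hydroxy-5-methoxy-8-[(2R)-1-methylpiperidin-2-yl]-2-phenyl-4H-chromen-4-one, via 1,3-diketone 16 (not isolated)
Conditions: LiHMDS (4.5 equiv), THF, −78 → −10 °C; 15 (1.05 equiv), −78 °C → rt; then AcOH, H2SO4 (2 equiv), 50 °C
Reagents that add atoms: none
Why: Claisen-type C-benzoylation of the enolate carbon inside the lithium polyanion gives the diketone without phenol protection (the product of a Baker–Venkataraman sequence reached directly); acid-catalysed cyclodehydration then forms O1-C2 and C2=C3, and only the hydroxyl next to the acyl group can close because the other flank is the methoxy group, so the 8-substituted flavone with free 7-OH should result while the protonated amine and the acyl-deactivated ring protect C2'.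

## Compound list

1 | piperidin-2-one | O=C1CCCCN1 | starting material
2 | methyl chloroformate | COC(=O)Cl | starting material
3 | methyl 2-oxopiperidine-1-carboxylate | COC(=O)N1CCCCC1=O | intermediate
4 | 5-methoxyresorcinol (5-methoxybenzene-1,3-diol) | COc1cc(O)cc(O)c1 | starting material
5 | 1-methoxy-3,5-bis{[2-(trimethylsilyl)ethoxy]methoxy}benzene | COc1cc(OCOCC[Si](C)(C)C)cc(OCOCC[Si](C)(C)C)c1 | intermediate
6 | (4-methoxy-2,6-bis{[2-(trimethylsilyl)ethoxy]methoxy}phenyl)lithium | [Li]c1c(OCOCC[Si](C)(C)C)cc(OC)cc1OCOCC[Si](C)(C)C | intermediate
7 | methyl N-[5-(4-methoxy-2,6-bis{[2-(trimethylsilyl)ethoxy]methoxy}phenyl)-5-oxopentyl]carbamate | COC(=O)NCCCCC(=O)c1c(OCOCC[Si](C)(C)C)cc(OC)cc1OCOCC[Si](C)(C)C | intermediate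
8 | racemic methyl N-[5-hydroxy-5-(4-methoxy-2,6-bis{[2-(trimethylsilyl)ethoxy]methoxy}phenyl)pentyl]carbamate | COC(=O)NCCCCC(O)c1c(OCOCC[Si](C)(C)C)cc(OC)cc1OCOCC[Si](C)(C)C | intermediate
9 | racemic methyl N-[5-(2,6-dihydroxy-4-methoxyphenyl)-5-hydroxypentyl]carbamate | COc1cc(O)c(C(O)CCCCNC(=O)OC)c(O)c1 | intermediate
10 | methyl N-[5-(2-hydroxy-4-methoxy-6-oxocyclohexa-2,4-dien-1-ylidene)pentyl]carbamate | COC1=CC(=O)C(=CCCCCNC(=O)OC)C(O)=C1 | intermediate
11 | methyl (2R)-2-(2,6-dihydroxy-4-methoxyphenyl)piperidine-1-carboxylate | COc1cc(O)c([C@H]2CCCCN2C(=O)OC)c(O)c1 | intermediate
12 | 5-methoxy-2-[(2R)-1-methylpiperidin-2-yl]benzene-1,3-diol | COc1cc(O)c([C@H]2CCCCN2C)c(O)c1 | intermediate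
13 | acetic anhydride | CC(=O)OC(C)=O | starting material
14 | 1-{2,4-dihydroxy-6-methoxy-3-[(2R)-1-methylpiperidin-2-yl]phenyl}ethan-1-one | COc1cc(O)c([C@H]2CCCCN2C)c(O)c1C(C)=O | intermediate
15 | benzoyl chloride | O=C(Cl)c1ccccc1 | starting material
16 | 1-{2,4-dihydroxy-6-methoxy-3-[(2R)-1-methylpiperidin-2-yl]phenyl}-3-phenylpropane-1,3-dione | COc1cc(O)c([C@H]2CCCCN2C)c(O)c1C(=O)CC(=O)c1ccccc1 | intermediate
17 | 7-hydroxy-5-methoxy-8-[(2R)-1-methylpiperidin-2-yl]-2-phenyl-4H-chromen-4-one | COc1cc(O)c([C@H]2CCCCN2C)c2oc(-c3ccccc3)cc(=O)c12 | target

## Step count and least certain steps

Total: 9 steps. Longest linear sequence: 8 steps (steps 2 to 9, from 4); step 1 is a one-step side branch.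

**Step 6 (key step, proposed new method).** The most likely failure is poor facial selectivity: the cation is so well stabilised that the ion pair may be loose, and the phosphate can bridge either ortho oxygen. Intermolecular alkylation of the electron-rich ring of a second molecule is the second risk.
Fallback with known chemistry, from 5 to 11: 5 is lithiated as in step 3 and formylated with DMF to 4-methoxy-2,6-bis(SEM-oxy)benzaldehyde F1. Condensation with (S)-2-methylpropane-2-sulfinamide and Ti(OEt)4 gives the (S,E)-N-sulfinyl aldimine F2. Addition of 4-chlorobutylmagnesium bromide in CH2Cl2 in the cold, through the six-membered magnesium chelate, should give the (S)-sulfinamide of the (1R)-5-chloro-1-arylpentylamine F3; the mirror-image auxiliary is used if the ortho acetal oxygens reverse the facial sense. KHMDS closes the ring by N-alkylation to the (2R)-1-[(S)-tert-butylsulfinyl]-2-arylpiperidine F4. HCl in MeOH at 0 °C removes the sulfinyl group to give the (2R)-2-arylpiperidine F5. 2 and Et3N give the methyl (2R)-2-arylpiperidine-1-carboxylate bis-SEM ether F6, and TBAF with ethylenediamine as in step 5 releases 11.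

**Step 3.** The hindered aryllithium may attack the exocyclic carbamate carbonyl of 3 (transfer of the methoxycarbonyl group) or add sluggishly.
Fallback, from 5 to 8: 5-aminopentan-1-ol is acylated with 2 (aq. NaHCO3) to methyl N-(5-hydroxypentyl)carbamate F7 and oxidised (SO3·pyridine, DMSO, Et3N) to methyl N-(5-oxopentyl)carbamate F8. 6, made from 5 and used in 2.2 equivalents after transmetalation with CeCl3 (one equivalent is spent on the N-H), adds to the aldehyde and gives 8 directly.

**Step 5.** The cleavage of aryl SEM ethers may need more heat than the product tolerates; base-induced loss of the benzylic hydroxyl from the phenoxide would then start an uncatalysed, racemic closure or oligomerisation, and untrapped formaldehyde could be captured by the ring.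
Fallback, from 7 to 9: the SEM groups are removed at the acid-stable ketone stage (HCl, MeOH) to give methyl N-[5-(2,6-dihydroxy-4-methoxyphenyl)-5-oxopentyl]carbamate F9. The phenols are silylated (TBSCl, imidazole, DMF) to the bis-TBS ketone F10. NaBH4 gives the racemic bis-TBS carbinol F11, and TBAF buffered with AcOH at −20 °C, a fast and cold desilylation, releases 9.

**Step 8.** Erosion of configuration by reversible ionisation of C2'-N1' under the Lewis acid, or slow acylation because the boron-bound ammonium deactivates the ring.
Fallback, from 12 to 14, under basic conditions throughout: 12 is converted with NaH and SEMCl into (2R)-2-[4-methoxy-2,6-bis(SEM-oxy)phenyl]-1-methylpiperidine F12. Directed metalation between an acetal ether and the methoxy group (s-BuLi, TMEDA, THF, −78 °C) and acylation with N-methoxy-N-methylacetamide give the acetyl bis-SEM ether F13. TBAF with ethylenediamine gives 14.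

**Step 9.** O-benzoylation of the phenoxides in place of C-benzoylation, or poor solubility of the polylithiated species; an extended acid treatment could also erode C2'.
Fallback, from 14 to 16: 14 is benzoylated on both phenols (benzoyl chloride, pyridine) to 4-acetyl-5-methoxy-2-[(2R)-1-methylpiperidin-2-yl]-1,3-phenylene dibenzoate F14. A Baker–Venkataraman shift (KOt-Bu, THF) gives the 1,3-diketone monobenzoate F15. K2CO3 in MeOH removes the remaining benzoate to give 16, which is closed with acid as in step 9.

Handling note: 12 is the intermediate most prone to loss of configuration and should be carried into step 8 without storage; 17 should not be heated for long in neutral protic solvents.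

## Further compounds

F1 | step 6 | 4-methoxy-2,6-bis{[2-(trimethylsilyl)ethoxy]methoxy}benzaldehyde | COc1cc(OCOCC[Si](C)(C)C)c(C=O)c(OCOCC[Si](C)(C)C)c1
F2 | step 6 | (S,E)-N-(4-methoxy-2,6-bis{[2-(trimethylsilyl)ethoxy]methoxy}benzylidene)-2-methylpropane-2-sulfinamide | CC(C)(C)[S@](=O)/N=C/c1c(OCOCC[Si](C)(C)C)cc(OC)cc1OCOCC[Si](C)(C)C
F3 | step 6 | (S)-N-[(1R)-5-chloro-1-(4-methoxy-2,6-bis{[2-(trimethylsilyl)ethoxy]methoxy}phenyl)pentyl]-2-methylpropane-2-sulfinamide | CC(C)(C)[S@](=O)N[C@H](CCCCCl)c1c(OCOCC[Si](C)(C)C)cc(OC)cc1OCOCC[Si](C)(C)C
F4 | step 6 | (2R)-1-[(S)-tert-butylsulfinyl]-2-(4-methoxy-2,6-bis{[2-(trimethylsilyl)ethoxy]methoxy}phenyl)piperidine | CC(C)(C)[S@](=O)N1CCCC[C@@H]1c1c(OCOCC[Si](C)(C)C)cc(OC)cc1OCOCC[Si](C)(C)C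
F5 | step 6 | (2R)-2-(4-methoxy-2,6-bis{[2-(trimethylsilyl)ethoxy]methoxy}phenyl)piperidine | COc1cc(OCOCC[Si](C)(C)C)c([C@H]2CCCCN2)c(OCOCC[Si](C)(C)C)c1
F6 | step 6 | methyl (2R)-2-(4-methoxy-2,6-bis{[2-(trimethylsilyl)ethoxy]methoxy}phenyl)piperidine-1-carboxylate | COc1cc(OCOCC[Si](C)(C)C)c([C@H]2CCCCN2C(=O)OC)c(OCOCC[Si](C)(C)C)c1
F7 | step 3 | methyl N-(5-hydroxypentyl)carbamate | COC(=O)NCCCCCO
F8 | step 3 | methyl N-(5-oxopentyl)carbamate | COC(=O)NCCCCC=O
F9 | step 5 | methyl N-[5-(2,6-dihydroxy-4-methoxyphenyl)-5-oxopentyl]carbamate | COC(=O)NCCCCC(=O)c1c(O)cc(OC)cc1O
F10 | step 5 | methyl N-[5-(2,6-bis{[tert-butyl(dimethyl)silyl]oxy}-4-methoxyphenyl)-5-oxopentyl]carbamate | COC(=O)NCCCCC(=O)c1c(O[Si](C)(C)C(C)(C)C)cc(OC)cc1O[Si](C)(C)C(C)(C)C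
F11 | step 5 | racemic methyl N-[5-(2,6-bis{[tert-butyl(dimethyl)silyl]oxy}-4-methoxyphenyl)-5-hydroxypentyl]carbamate | COC(=O)NCCCCC(O)c1c(O[Si](C)(C)C(C)(C)C)cc(OC)cc1O[Si](C)(C)C(C)(C)C
F12 | step 8 | (2R)-2-(4-methoxy-2,6-bis{[2-(trimethylsilyl)ethoxy]methoxy}phenyl)-1-methylpiperidine | COc1cc(OCOCC[Si](C)(C)C)c([C@H]2CCCCN2C)c(OCOCC[Si](C)(C)C)c1
F13 | step 8 | 1-{6-methoxy-3-[(2R)-1-methylpiperidin-2-yl]-2,4-bis{[2-(trimethylsilyl)ethoxy]methoxy}phenyl}ethan-1-one | COc1cc(OCOCC[Si](C)(C)C)c([C@H]2CCCCN2C)c(OCOCC[Si](C)(C)C)c1C(C)=O
F14 | step 9 | 4-acetyl-5-methoxy-2-[(2R)-1-methylpiperidin-2-yl]-1,3-phenylene dibenzoate | COc1cc(OC(=O)c2ccccc2)c([C@H]2CCCCN2C)c(OC(=O)c2ccccc2)c1C(C)=O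
F15 | step 9 | 3-hydroxy-5-methoxy-2-[(2R)-1-methylpiperidin-2-yl]-4-(3-oxo-3-phenylpropanoyl)phenyl benzoate | COc1cc(OC(=O)c2ccccc2)c([C@H]2CCCCN2C)c(O)c1C(=O)CC(=O)c1ccccc1
A1 | alternative 1 | (R)-5-methoxy-8-(1-methylpiperidin-2-yl)-4-oxo-2-phenyl-4H-chromen-7-yl benzoate | COc1cc(OC(=O)c2ccccc2)c([C@H]2CCCCN2C)c2oc(-c3ccccc3)cc(=O)c12
A2 | alternative 1 | 5-methoxy-2-[(2R)-1-methylpiperidin-2-yl]-4-[(triphenyl-λ5-phosphanylidene)acetyl]-1,3-phenylene dibenzoate | COc1cc(OC(=O)c2ccccc2)c([C@H]2CCCCN2C)c(OC(=O)c2ccccc2)c1C(=O)C=P(c1ccccc1)(c1ccccc1)c1ccccc1
A3 | alternative 2 | (R)-5-methoxy-8-(1-methyl-1,2,3,6-tetrahydropyridin-2-yl)-4-oxo-2-phenyl-4H-chromen-7-yl acetate | COc1cc(OC(C)=O)c([C@H]2CC=CCN2C)c2oc(-c3ccccc3)cc(=O)c12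
A4 | alternative 2 | (R)-5-methoxy-8-{1-[methyl(prop-2-en-1-yl)amino]but-3-en-1-yl}-4-oxo-2-phenyl-4H-chromen-7-yl acetate | COc1cc(OC(C)=O)c([C@@H](CC=C)N(C)CC=C)c2oc(-c3ccccc3)cc(=O)c12
A5 | alternative 2 | 7-hydroxy-5-methoxy-4-oxo-2-phenyl-4H-chromene-8-carbaldehyde | COc1cc(O)c(C=O)c2oc(-c3ccccc3)cc(=O)c12
A6 | alternative 3 | (R)-configured piperidine-fused 1,3-benzoxazin-2-one bearing the spectator piperidine-1-carboxylate | COc1cc(OC(=O)N3CCCCC3)c2[C@H]3CCCCN3C(=O)Oc2c1
A7 | alternative 3 | 2-bromo-5-methoxy-1,3-phenylene bis(piperidine-1-carboxylate) | COc1cc(OC(=O)N2CCCCC2)c(Br)c(OC(=O)N2CCCCC2)c1
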